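**Retrosynthetic overview**
1. Target ⇐ C11 4‑methoxybenzyl ether cleavage ⇐ C5 alcohol oxidation ⇐ macrocycle closed last at C8≡C9 by ring‑closing alkyne metathesis, then Z‑selective semi‑reduction.
2. Acyclic diyne ⇐ intermolecular Still–Gennari olefination (Z‑C2=C3) between a phosphonopropanoate already esterified to C19–OH and a C3–C8 enynal (Evans aldol sets C4).
3. C19–C20 bond and C19 ⇐ Nozaki–Hiyama–Kishi addition of an epoxy vinyl iodide (oxirane from Sharpless epoxidation) to a C19 aldehyde.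
4. C10–C11 bond, C11 and the alkyne handle ⇐ new phosphoric‑acid‑catalysed 2‑butynylation of a Z‑enal (Z‑C12=C13 from Still–Gennari).
5. Oxolane ⇐ 5‑exo‑tet mesylate displacement with inversion at C17 after an Evans syn‑aldol on a 2‑deoxy‑D‑ribose aldehyde (C14, C15 from the sugar). Ring order: oxolane first, oxirane made on the side‑chain piece, macrolactone ring last.

Assumption: the SMILES is taken as drawn. Numbering used below: C1 = lactone carbonyl, round the macrocycle to C19 (carbon bearing the lactone oxygen), C20–C24 = side chain (C22/C23 oxirane); methyls on C2, C4, C6, C12, C18; OMe on C15; oxolane oxygen bridges C14 and C17. In this numbering the target is 2Z,4S,6E,8Z,11R,12Z,14R,15S,17R,18R,19R,20E,22R,23R.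

**Route**

Step 1
Reactants: 1 2-deoxy-D-ribose
Product: 2 (2R,3S)-4-(1,3-dithian-2-yl)butane-1,2,3-triol
Conditions: propane-1,3-dithiol, conc. aq. HCl, 0 → 23 °C
Reagents that add atoms: propane-1,3-dithiol, SCCCS
Why: Acid-catalysed dithioacetalisation opens the lactol and masks the future C17 aldehyde, while C14 (R) and C15 (S) are the untouched C4 and C3 of the sugar.

Step 2
Reactants: 2 (2R,3S)-4-(1,3-dithian-2-yl)butane-1,2,3-triol
Product: 3 (1S)-2-(1,3-dithian-2-yl)-1-[(4R)-2,2-dimethyl-1,3-dioxolan-4-yl]ethan-1-ol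
Conditions: 2,2-dimethoxypropane, TsOH·H2O (cat.), acetone, 0 °C
Reagents that add atoms: 2,2-dimethoxypropane, COC(C)(C)OC
Why: Kinetic acetonide formation takes the terminal 1,2-diol (monosubstituted dioxolane) and leaves only the C15 hydroxyl free.

Step 3
Reactants: 3 (1S)-2-(1,3-dithian-2-yl)-1-[(4R)-2,2-dimethyl-1,3-dioxolan-4-yl]ethan-1-ol
Product: 4 2-[(2S)-2-[(4R)-2,2-dimethyl-1,3-dioxolan-4-yl]-2-methoxyethyl]-1,3-dithiane
Conditions: NaH, MeI, THF, 0 → 23 °C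
Reagents that add atoms: iodomethane, CI
Why: Williamson etherification installs the C15 methoxy group with retention, because the C–O bond of the stereocentre is not touched.

Step 4
Reactants: 4 2-[(2S)-2-[(4R)-2,2-dimethyl-1,3-dioxolan-4-yl]-2-methoxyethyl]-1,3-dithiane
Product: 5 (3S)-3-[(4R)-2,2-dimethyl-1,3-dioxolan-4-yl]-3-methoxypropanal
Conditions: MeI, CaCO3, MeCN–H2O (4:1), 45 °C
Reagents that add atoms: water, O
Why: S-Alkylative dithiane hydrolysis under carbonate buffering frees the C17 aldehyde without cleaving the acetonide or eliminating the β-methoxy group.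

Step 5
Reactants: 5 (3S)-3-[(4R)-2,2-dimethyl-1,3-dioxolan-4-yl]-3-methoxypropanal; 6 (4R)-4-benzyl-3-propanoyl-1,3-oxazolidin-2-one
Product: 7 (4R)-4-benzyl-3-[(2R,3S,5S)-5-[(4R)-2,2-dimethyl-1,3-dioxolan-4-yl]-3-hydroxy-5-methoxy-2-methylpentanoyl]-1,3-oxazolidin-2-one
Conditions: 6, Bu2BOTf, iPr2NEt, CH2Cl2, −78 → 0 °C; then 5, −78 → 0 °C; then MeOH, aq. NaH2PO4/Na2HPO4, H2O2, 0 °C
Reagents that add atoms: none
Why: Evans syn-aldol, in which the Z-boron enolate reacts through a Zimmerman–Traxler chair on the face away from the benzyl group, sets C18 in its final configuration and C17–OH as S (to be inverted on ring closure).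

Step 6
Reactants: 7 (4R)-4-benzyl-3-[(2R,3S,5S)-5-[(4R)-2,2-dimethyl-1,3-dioxolan-4-yl]-3-hydroxy-5-methoxy-2-methylpentanoyl]-1,3-oxazolidin-2-one
Product: 8 (2S,3S,5S)-5-[(4R)-2,2-dimethyl-1,3-dioxolan-4-yl]-5-methoxy-2-methylpentane-1,3-diol
Conditions: LiBH4, MeOH (1 equiv), THF, 0 °C
Reagents that add atoms: none
Why: Hydride reduction of the exocyclic imide carbonyl expels the auxiliary and gives the 1,3-diol without touching C17 or C18.

Step 7
Reactants: 8 (2S,3S,5S)-5-[(4R)-2,2-dimethyl-1,3-dioxolan-4-yl]-5-methoxy-2-methylpentane-1,3-diol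
Product: 9 (2S,3S,5S)-1-[tert-butyl(diphenyl)silyl]oxy-5-[(4R)-2,2-dimethyl-1,3-dioxolan-4-yl]-5-methoxy-2-methylpentan-3-ol
Conditions: tert-butyl(chloro)diphenylsilane, imidazole, CH2Cl2, 0 °C
Reagents that add atoms: tert-butyl(chloro)diphenylsilane, CC(C)(C)[Si](Cl)(c1ccccc1)c1ccccc1
Why: The bulky silyl chloride reacts only with the primary C19 hydroxyl (selective silyl ether protection).

Step 8
Reactants: 9 (2S,3S,5S)-1-[tert-butyl(diphenyl)silyl]oxy-5-[(4R)-2,2-dimethyl-1,3-dioxolan-4-yl]-5-methoxy-2-methylpentan-3-ol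
Product: 10 (2S,3S,5S)-1-[tert-butyl(diphenyl)silyl]oxy-5-[(4R)-2,2-dimethyl-1,3-dioxolan-4-yl]-5-methoxy-2-methylpentan-3-yl methanesulfonate
Conditions: MsCl, Et3N, CH2Cl2, 0 °C
Reagents that add atoms: methanesulfonyl chloride, CS(=O)(=O)Cl
Why: Sulfonylation of the secondary C17 hydroxyl (retention) turns it into the leaving group for the ring closure.

Step 9
Reactants: 10 (2S,3S,5S)-1-[tert-butyl(diphenyl)silyl]oxy-5-[(4R)-2,2-dimethyl-1,3-dioxolan-4-yl]-5-methoxy-2-methylpentan-3-yl methanesulfonate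
Product: 11 [(2R,3S,5R)-5-[(2S)-1-[tert-butyl(diphenyl)silyl]oxypropan-2-yl]-3-methoxyoxolan-2-yl]methanol
Conditions: AcOH–H2O (4:1), 40 °C; concentrate; then K2CO3, MeOH, 45 °C
Reagents that add atoms: none
Why: Acetal hydrolysis frees the C13/C14 diol and the C14 hydroxyl displaces the C17 mesylate in a 5-exo-tet Williamson SN2 cyclisation (faster than the 6-exo path through the C13 hydroxyl), inverting C17 to R and giving the 2,5-cis oxolane.

Step 10
Reactants: 11 [(2R,3S,5R)-5-[(2S)-1-[tert-butyl(diphenyl)silyl]oxypropan-2-yl]-3-methoxyoxolan-2-yl]methanol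
Product: 12 (2S,3S,5R)-5-[(2S)-1-[tert-butyl(diphenyl)silyl]oxypropan-2-yl]-3-methoxyoxolane-2-carbaldehyde
Conditions: Dess–Martin periodinane, NaHCO3, CH2Cl2, 0 → 23 °C
Reagents that add atoms: none
Why: Buffered Dess–Martin oxidation of the primary alcohol gives the α-alkoxy aldehyde without epimerising C14.

Step 11
Reactants: 12 (2S,3S,5R)-5-[(2S)-1-[tert-butyl(diphenyl)silyl]oxypropan-2-yl]-3-methoxyoxolane-2-carbaldehyde; 13 ethyl 2-[bis(2,2,2-trifluoroethoxy)phosphoryl]propanoate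
Product: 14 ethyl (2Z)-3-[(2R,3S,5R)-5-[(2S)-1-[tert-butyl(diphenyl)silyl]oxypropan-2-yl]-3-methoxyoxolan-2-yl]-2-methylprop-2-enoate
Conditions: 13, KN(SiMe3)2, 18-crown-6, THF, −78 °C; then 12
Reagents that add atoms: none
Why: Still–Gennari olefination, in which the electron-poor bis(trifluoroethyl) phosphonate eliminates fast from the kinetic adduct, gives the Z-trisubstituted C12=C13 alkene (C11 cis to C14).

Step 12
Reactants: 14 ethyl (2Z)-3-[(2R,3S,5R)-5-[(2S)-1-[tert-butyl(diphenyl)silyl]oxypropan-2-yl]-3-methoxyoxolan-2-yl]-2-methylprop-2-enoate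
Product: 15 (2Z)-3-[(2R,3S,5R)-5-[(2S)-1-[tert-butyl(diphenyl)silyl]oxypropan-2-yl]-3-methoxyoxolan-2-yl]-2-methylprop-2-en-1-ol
Conditions: iBu2AlH, CH2Cl2, −78 °C; aq. potassium sodium tartrate
Reagents that add atoms: none
Why: 1,2-Reduction of the enoate with the aluminium hydride gives the allylic alcohol with the Z geometry intact.

Step 13
Reactants: 15 (2Z)-3-[(2R,3S,5R)-5-[(2S)-1-[tert-butyl(diphenyl)silyl]oxypropan-2-yl]-3-methoxyoxolan-2-yl]-2-methylprop-2-en-1-ol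
Product: 16 (2Z)-3-[(2R,3S,5R)-5-[(2S)-1-[tert-butyl(diphenyl)silyl]oxypropan-2-yl]-3-methoxyoxolan-2-yl]-2-methylprop-2-enal
Conditions: MnO2, CH2Cl2, 23 °C
Reagents that add atoms: none
Why: MnO2 oxidises the allylic alcohol selectively under neutral conditions that do not isomerise the Z-trisubstituted alkene.

Step 14
Reactants: 17 but-2-yn-1-ol
Product: 18 but-2-yn-1-yl methyl carbonate
Conditions: ClCO2Me, pyridine, CH2Cl2, 0 °C
Reagents that add atoms: methyl chloroformate, COC(=O)Cl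
Why: O-Acylation gives the propargylic carbonate leaving group needed for the copper-catalysed borylation.

Step 15
Reactants: 18 but-2-yn-1-yl methyl carbonate
Product: 19 2-(buta-2,3-dien-2-yl)-4,4,5,5-tetramethyl-1,3,2-dioxaborolane
Conditions: bis(pinacolato)diboron, CuCl (5 mol%), 4,5-bis(diphenylphosphino)-9,9-dimethylxanthene (5 mol%), KOtBu (10 mol%), THF, 23 °C
Reagents that add atoms: bis(pinacolato)diboron, CC1(C)OB(OC1(C)C)B1OC(C)(C)C(C)(C)O1
Why: Copper-catalysed SN2′ borylation, in which the boryl-copper adds across the alkyne with boron on the methyl-bearing carbon and the carbonate is lost by β-elimination, gives the 1-methylallenylboronate.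

Step 16
Reactants: 16 (2Z)-3-[(2R,3S,5R)-5-[(2S)-1-[tert-butyl(diphenyl)silyl]oxypropan-2-yl]-3-methoxyoxolan-2-yl]-2-methylprop-2-enal; 19 2-(buta-2,3-dien-2-yl)-4,4,5,5-tetramethyl-1,3,2-dioxaborolane
Product: 20 (1Z,3R)-1-[(2R,3S,5R)-5-[(2S)-1-[tert-butyl(diphenyl)silyl]oxypropan-2-yl]-3-methoxyoxolan-2-yl]-2-methylhept-1-en-5-yn-3-ol
Conditions: (R)-3,3′-bis(2,4,6-triisopropylphenyl)-1,1′-binaphthyl-2,2′-diyl hydrogen phosphate ((R)-TRIP, 10 mol%), 4 Å molecular sieves, toluene, −20 °C; aq. NaHCO3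
Reagents that add atoms: none
Why: Proposed new method: enantioselective 2-butynylation under chiral phosphoric acid catalysis, in which the P–OH hydrogen-bonds to the pseudo-axial pinacol oxygen of 19 (raising boron Lewis acidity) and the P=O engages the formyl C–H, so the aldehyde and the allenylboronate react through a closed six-membered chair SE2′ transition state where the CH2 terminus of the allene attacks the Re face of the C11 aldehyde (sets 11R), forming C10–C11 and turning the boron-bearing carbon into the methyl-capped alkyne needed for the later ring closure, the 1-methyl group lying in the allene plane away from the forming bond; closest known reaction type: phosphoric-acid-catalysed propargylation of aldehydes with unsubstituted allenylboronic acid pinacol ester and uncatalysed thermal additions of substituted allenylboronates, not yet shown for a 1-alkyl-substituted allenylboronate or a hindered Z-2-methyl enal.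

Step 17
Reactants: 20 (1Z,3R)-1-[(2R,3S,5R)-5-[(2S)-1-[tert-butyl(diphenyl)silyl]oxypropan-2-yl]-3-methoxyoxolan-2-yl]-2-methylhept-1-en-5-yn-3-ol
Product: 21 tert-butyl-[(2S)-2-[(2R,4S,5R)-4-methoxy-5-[(1Z,3R)-3-[(4-methoxyphenyl)methoxy]-2-methylhept-1-en-5-yn-1-yl]oxolan-2-yl]propoxy]-diphenylsilane
Conditions: NaH, 4-methoxybenzyl chloride, Bu4NI (cat.), DMF, 0 → 23 °C
Reagents that add atoms: 4-methoxybenzyl chloride, COc1ccc(CCl)cc1
Why: Williamson etherification of the C11 alkoxide (C11–O bond untouched) gives a benzyl-type ether that survives fluoride, the alkylidyne catalyst and buffered HF and is removed oxidatively at the end.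

Step 18
Reactants: 21 tert-butyl-[(2S)-2-[(2R,4S,5R)-4-methoxy-5-[(1Z,3R)-3-[(4-methoxyphenyl)methoxy]-2-methylhept-1-en-5-yn-1-yl]oxolan-2-yl]propoxy]-diphenylsilane
Product: 22 (2S)-2-[(2R,4S,5R)-4-methoxy-5-[(1Z,3R)-3-[(4-methoxyphenyl)methoxy]-2-methylhept-1-en-5-yn-1-yl]oxolan-2-yl]propan-1-ol
Conditions: Bu4NF, THF, 23 °C
Reagents that add atoms: none
Why: Fluoride-driven desilylation (strong Si–F bond) frees the primary C19 alcohol while the benzyl-type ether is inert.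

Step 19
Reactants: 22 (2S)-2-[(2R,4S,5R)-4-methoxy-5-[(1Z,3R)-3-[(4-methoxyphenyl)methoxy]-2-methylhept-1-en-5-yn-1-yl]oxolan-2-yl]propan-1-ol
Product: 23 (2R)-2-[(2R,4S,5R)-4-methoxy-5-[(1Z,3R)-3-[(4-methoxyphenyl)methoxy]-2-methylhept-1-en-5-yn-1-yl]oxolan-2-yl]propanal
Conditions: Dess–Martin periodinane, NaHCO3, CH2Cl2, 0 °C; used at once
Reagents that add atoms: none
Why: Buffered Dess–Martin oxidation gives the α-methyl aldehyde without epimerising C18 or opening the oxolane by β-elimination.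

Step 20
Reactants: 24 (2E)-but-2-en-1-ol
Product: 25 [(2R,3R)-3-methyloxiran-2-yl]methanol
Conditions: Ti(OiPr)4 (10 mol%), D-(−)-diisopropyl tartrate (12 mol%), t-BuOOH, 4 Å molecular sieves, CH2Cl2, −20 °C
Reagents that add atoms: tert-butyl hydroperoxide, CC(C)(C)OO
Why: Sharpless asymmetric epoxidation, in which the titanium–D-tartrate complex delivers oxygen to one face of the E-allylic alcohol, sets C22 and C23 as the (R,R)-trans-oxirane.

Step 21
Reactants: 25 [(2R,3R)-3-methyloxiran-2-yl]methanol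
Product: 27 (2R,3R)-2-[(E)-2-iodoethenyl]-3-methyloxirane, via epoxy aldehyde 26 (not isolated)
Conditions: Dess–Martin periodinane, NaHCO3, CH2Cl2, 0 °C; filter; then CHI3, CrCl2, THF, 0 °C
Reagents that add atoms: iodoform, IC(I)I
Why: Buffered Dess–Martin oxidation and Takai olefination (the gem-dichromium carbenoid from CHI3/CrCl2 adds to the aldehyde and eliminates anti) give the E-vinyl iodide without touching the oxirane stereocentres.

Step 22
Reactants: 23 (2R)-2-[(2R,4S,5R)-4-methoxy-5-[(1Z,3R)-3-[(4-methoxyphenyl)methoxy]-2-methylhept-1-en-5-yn-1-yl]oxolan-2-yl]propanal; 27 (2R,3R)-2-[(E)-2-iodoethenyl]-3-methyloxirane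
Product: 28 (1E,3R,4S)-4-[(2R,4S,5R)-4-methoxy-5-[(1Z,3R)-3-[(4-methoxyphenyl)methoxy]-2-methylhept-1-en-5-yn-1-yl]oxolan-2-yl]-1-[(2R,3R)-3-methyloxiran-2-yl]pent-1-en-3-ol
Conditions: CrCl2 (5 equiv), NiCl2 (2 mol%), DMSO, 23 °C
Reagents that add atoms: none
Why: Nozaki–Hiyama–Kishi coupling, in which nickel-catalysed formation of the E-alkenylchromium reagent (geometry retained) is followed by chemoselective aldehyde addition with Felkin–Anh attack anti to the C17 oxolane carbon (reinforced by the 1,3-anti preference of the β-alkoxy group), sets 19R; the minor 19S epimer is removed by chromatography.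

Step 23
Reactants: 13 ethyl 2-[bis(2,2,2-trifluoroethoxy)phosphoryl]propanoate
Product: 29 2-[bis(2,2,2-trifluoroethoxy)phosphoryl]propanoic acid
Conditions: LiOH (1.05 equiv), THF–H2O, 0 °C; then 1 M HCl
Reagents that add atoms: lithium hydroxide, [Li+].[OH-]
Why: Saponification of the carboxylic ester with one equivalent of hydroxide at 0 °C leaves the trifluoroethyl phosphonate esters intact.

Step 24
Reactants: 28 (1E,3R,4S)-4-[(2R,4S,5R)-4-methoxy-5-[(1Z,3R)-3-[(4-methoxyphenyl)methoxy]-2-methylhept-1-en-5-yn-1-yl]oxolan-2-yl]-1-[(2R,3R)-3-methyloxiran-2-yl]pent-1-en-3-ol; 29 2-[bis(2,2,2-trifluoroethoxy)phosphoryl]propanoic acid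
Product: 30 (1E,3R,4R)-4-[(2R,4S,5R)-4-methoxy-5-[(1Z,3R)-3-[(4-methoxyphenyl)methoxy]-2-methylhept-1-en-5-yn-1-yl]oxolan-2-yl]-1-[(2R,3R)-3-methyloxiran-2-yl]pent-1-en-3-yl 2-[bis(2,2,2-trifluoroethoxy)phosphoryl]propanoate (both epimers at the phosphonate carbon)
Conditions: DCC, DMAP (10 mol%), CH2Cl2, 0 → 23 °C
Reagents that add atoms: none
Why: Steglich-type carbodiimide esterification acylates the C19 hydroxyl with retention and places the C1–C2 unit on the alcohol before the Z-alkene is made.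

Step 25
Reactants: 17 but-2-yn-1-ol; 31 2-(triphenyl-λ5-phosphanylidene)propanal
Product: 33 (2E)-2-methylhex-2-en-4-ynal, via but-2-ynal 32 (not isolated)
Conditions: MnO2, CH2Cl2, 23 → 40 °C
Reagents that add atoms: none
Why: Tandem MnO2 oxidation–Wittig reaction traps the volatile ynal in situ with the stabilised ylide, which gives the E-trisubstituted C6=C7 enal.

Step 26
Reactants: 33 (2E)-2-methylhex-2-en-4-ynal; 6 (4R)-4-benzyl-3-propanoyl-1,3-oxazolidin-2-one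
Product: 34 (4R)-4-benzyl-3-[(2R,3R,4E)-3-hydroxy-2,4-dimethyloct-4-en-6-ynoyl]-1,3-oxazolidin-2-one
Conditions: 6, Bu2BOTf, iPr2NEt, CH2Cl2, −78 → 0 °C; then 33, −78 → 0 °C; then MeOH, aq. NaH2PO4/Na2HPO4, H2O2, 0 °C
Reagents that add atoms: none
Why: Evans syn-aldol through the Z-boron enolate and a Zimmerman–Traxler chair sets C4 in its final configuration and C5 as R (C5 is oxidised later).

Step 27
Reactants: 34 (4R)-4-benzyl-3-[(2R,3R,4E)-3-hydroxy-2,4-dimethyloct-4-en-6-ynoyl]-1,3-oxazolidin-2-one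
Product: 35 (4R)-4-benzyl-3-[(2R,3R,4E)-2,4-dimethyl-3-(triethylsilyloxy)oct-4-en-6-ynoyl]-1,3-oxazolidin-2-one
Conditions: Et3SiOTf, 2,6-lutidine, CH2Cl2, −78 °C
Reagents that add atoms: triethylsilyl trifluoromethanesulfonate, CC[Si](CC)(CC)OS(=O)(=O)C(F)(F)F
Why: O-Silylation protects the C5 hydroxyl as a triethylsilyl ether that can later be removed in the presence of the C11 benzyl-type ether.

Step 28
Reactants: 35 (4R)-4-benzyl-3-[(2R,3R,4E)-2,4-dimethyl-3-(triethylsilyloxy)oct-4-en-6-ynoyl]-1,3-oxazolidin-2-one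
Product: 36 (2S,3R,4E)-2,4-dimethyl-3-(triethylsilyloxy)oct-4-en-6-yn-1-ol
Conditions: LiBH4, MeOH (1 equiv), THF, 0 °C
Reagents that add atoms: none
Why: Hydride reduction of the imide carbonyl removes the auxiliary and gives the primary C3 alcohol without affecting C4.

Step 29
Reactants: 36 (2S,3R,4E)-2,4-dimethyl-3-(triethylsilyloxy)oct-4-en-6-yn-1-ol
Product: 37 (2R,3R,4E)-2,4-dimethyl-3-(triethylsilyloxy)oct-4-en-6-ynal
Conditions: Dess–Martin periodinane, NaHCO3, CH2Cl2, 0 °C; used at once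
Reagents that add atoms: none
Why: Buffered Dess–Martin oxidation gives the α-methyl aldehyde without epimerising C4.

Step 30
Reactants: 30 (1E,3R,4R)-4-[(2R,4S,5R)-4-methoxy-5-[(1Z,3R)-3-[(4-methoxyphenyl)methoxy]-2-methylhept-1-en-5-yn-1-yl]oxolan-2-yl]-1-[(2R,3R)-3-methyloxiran-2-yl]pent-1-en-3-yl 2-[bis(2,2,2-trifluoroethoxy)phosphoryl]propanoate; 37 (2R,3R,4E)-2,4-dimethyl-3-(triethylsilyloxy)oct-4-en-6-ynal
Product: 38 (1E,3R,4R)-4-[(2R,4S,5R)-4-methoxy-5-[(1Z,3R)-3-[(4-methoxyphenyl)methoxy]-2-methylhept-1-en-5-yn-1-yl]oxolan-2-yl]-1-[(2R,3R)-3-methyloxiran-2-yl]pent-1-en-3-yl (2Z,4S,5R,6E)-2,4,6-trimethyl-5-(triethylsilyloxy)deca-2,6-dien-8-ynoate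
Conditions: 30, KN(SiMe3)2, 18-crown-6, THF, −78 °C; then 37, −78 °C
Reagents that add atoms: none
Why: Intermolecular Still–Gennari olefination, in which the potassium phosphonate anion adds to the aldehyde and the bis(trifluoroethyl) phosphate eliminates fast from the kinetic adduct, forms the Z-C2=C3 enoate directly on the preformed C19 ester without epimerising C4.

Step 31
Reactants: 38 (1E,3R,4R)-4-[(2R,4S,5R)-4-methoxy-5-[(1Z,3R)-3-[(4-methoxyphenyl)methoxy]-2-methylhept-1-en-5-yn-1-yl]oxolan-2-yl]-1-[(2R,3R)-3-methyloxiran-2-yl]pent-1-en-3-yl (2Z,4S,5R,6E)-2,4,6-trimethyl-5-(triethylsilyloxy)deca-2,6-dien-8-ynoate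
Product: 39 C8≡C9 cycloalkyne macrolactone (2Z,4S,5R,6E,11R,12Z,14R,15S,17R,18R,19R; 5-OSiEt3; 11-O-(4-methoxybenzyl); 15-OMe; 14,17-oxolane; C19 (E)-2-[(2R,3R)-3-methyloxiran-2-yl]ethenyl)
Conditions: Mo(≡C-C6H4-4-OMe)(OSiPh3)3 (20 mol%), 5 Å molecular sieves, toluene (2 mM), 23 → 60 °C
Reagents that add atoms: none
Why: Ring-closing alkyne metathesis, in which the molybdenum alkylidyne exchanges the two methyl-capped alkynes through metallacyclobutadienes while 2-butyne is trapped by the sieves, closes the macrolactone ring (20-membered along the carbon chain) at C8≡C9 and leaves alkenes, oxirane, esters and ethers alone.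

Step 32
Reactants: 39 C8≡C9 cycloalkyne macrolactone
Product: 40 (8Z)-diene macrolactone (2Z,4S,5R,6E,8Z,11R,12Z,14R,15S,17R,18R,19R; 5-OSiEt3; 11-O-(4-methoxybenzyl))
Conditions: Zn dust activated with Cu(OAc)2 and AgNO3, THF–MeOH–H2O (1:1:1), 40 °C
Reagents that add atoms: none
Why: Boland-type reduction with activated zinc reduces only the conjugated (enyne) triple bond with cis delivery of two hydrogens, giving the 8Z alkene of the 6E,8Z-diene without over-reduction or attack on the vinyl oxirane.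

Step 33
Reactants: 40 (8Z)-diene macrolactone
Product: 41 C5 alcohol macrolactone (5R-OH; 11-O-(4-methoxybenzyl))
Conditions: HF·pyridine, pyridine, THF, 0 °C
Reagents that add atoms: none
Why: Buffered HF cleaves the triethylsilyl ether (Si–F bond formation) while the benzyl-type ether, the oxirane and the esters survive.

Step 34
Reactants: 41 C5 alcohol macrolactone
Product: 42 C5 ketone macrolactone (11-O-(4-methoxybenzyl) ether of the target)
Conditions: Dess–Martin periodinane, NaHCO3, CH2Cl2, 0 °C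
Reagents that add atoms: none
Why: Dess–Martin oxidation converts the dienylic C5 alcohol into the ketone under buffered, non-basic conditions that neither epimerise C4 nor move the C2=C3 alkene into conjugation.

Step 35
Reactants: 42 C5 ketone macrolactone
Product: 43 CNP0117824.1 (target)
Conditions: DDQ, CH2Cl2–aq. NaH2PO4/Na2HPO4 (pH 7), 0 °C
Reagents that add atoms: none
Why: Oxidative cleavage of the 4-methoxybenzyl ether (hydride abstraction by DDQ from the electron-rich benzylic position, then hydrolysis of the oxocarbenium ion) frees the C11 alcohol at neutral pH and leaves the oxirane, the dienone and the β,γ-unsaturated ketone untouched.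

**Compound list**
1 | 2-deoxy-D-ribose | O=CC[C@H](O)[C@H](O)CO | starting material
2 | (2R,3S)-4-(1,3-dithian-2-yl)butane-1,2,3-triol | S1CCCSC1C[C@H](O)[C@H](O)CO | intermediate
3 | (1S)-2-(1,3-dithian-2-yl)-1-[(4R)-2,2-dimethyl-1,3-dioxolan-4-yl]ethan-1-ol | S1CCCSC1C[C@H](O)[C@H]1COC(C)(C)O1 | intermediate
4 | 2-[(2S)-2-[(4R)-2,2-dimethyl-1,3-dioxolan-4-yl]-2-methoxyethyl]-1,3-dithiane | S1CCCSC1C[C@H](OC)[C@H]1COC(C)(C)O1 | intermediate
5 | (3S)-3-[(4R)-2,2-dimethyl-1,3-dioxolan-4-yl]-3-methoxypropanal | O=CC[C@H](OC)[C@H]1COC(C)(C)O1 | intermediate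
6 | (4R)-4-benzyl-3-propanoyl-1,3-oxazolidin-2-one | CCC(=O)N1[C@H](Cc2ccccc2)COC1=O | starting material
7 | (4R)-4-benzyl-3-[(2R,3S,5S)-5-[(4R)-2,2-dimethyl-1,3-dioxolan-4-yl]-3-hydroxy-5-methoxy-2-methylpentanoyl]-1,3-oxazolidin-2-one | O=C([C@H](C)[C@@H](O)C[C@H](OC)[C@H]1COC(C)(C)O1)N1[C@H](Cc2ccccc2)COC1=O | intermediate
8 | (2S,3S,5S)-5-[(4R)-2,2-dimethyl-1,3-dioxolan-4-yl]-5-methoxy-2-methylpentane-1,3-diol | OC[C@H](C)[C@@H](O)C[C@H](OC)[C@H]1COC(C)(C)O1 | intermediate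
9 | (2S,3S,5S)-1-[tert-butyl(diphenyl)silyl]oxy-5-[(4R)-2,2-dimethyl-1,3-dioxolan-4-yl]-5-methoxy-2-methylpentan-3-ol | CC(C)(C)[Si](c1ccccc1)(c1ccccc1)OC[C@H](C)[C@@H](O)C[C@H](OC)[C@H]1COC(C)(C)O1 | intermediate
10 | (2S,3S,5S)-1-[tert-butyl(diphenyl)silyl]oxy-5-[(4R)-2,2-dimethyl-1,3-dioxolan-4-yl]-5-methoxy-2-methylpentan-3-yl methanesulfonate | CC(C)(C)[Si](c1ccccc1)(c1ccccc1)OC[C@H](C)[C@@H](OS(C)(=O)=O)C[C@H](OC)[C@H]1COC(C)(C)O1 | intermediate
11 | [(2R,3S,5R)-5-[(2S)-1-[tert-butyl(diphenyl)silyl]oxypropan-2-yl]-3-methoxyoxolan-2-yl]methanol | CO[C@H]1C[C@H]([C@@H](C)CO[Si](c2ccccc2)(c2ccccc2)C(C)(C)C)O[C@@H]1CO | intermediate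
12 | (2S,3S,5R)-5-[(2S)-1-[tert-butyl(diphenyl)silyl]oxypropan-2-yl]-3-methoxyoxolane-2-carbaldehyde | CO[C@H]1C[C@H]([C@@H](C)CO[Si](c2ccccc2)(c2ccccc2)C(C)(C)C)O[C@@H]1C=O | intermediate
13 | ethyl 2-[bis(2,2,2-trifluoroethoxy)phosphoryl]propanoate (racemic) | CCOC(=O)C(C)P(=O)(OCC(F)(F)F)OCC(F)(F)F | starting material
14 | ethyl (2Z)-3-[(2R,3S,5R)-5-[(2S)-1-[tert-butyl(diphenyl)silyl]oxypropan-2-yl]-3-methoxyoxolan-2-yl]-2-methylprop-2-enoate | CO[C@H]1C[C@H]([C@@H](C)CO[Si](c2ccccc2)(c2ccccc2)C(C)(C)C)O[C@@H]1/C=C(/C)C(=O)OCC | intermediate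
15 | (2Z)-3-[(2R,3S,5R)-5-[(2S)-1-[tert-butyl(diphenyl)silyl]oxypropan-2-yl]-3-methoxyoxolan-2-yl]-2-methylprop-2-en-1-ol | CO[C@H]1C[C@H]([C@@H](C)CO[Si](c2ccccc2)(c2ccccc2)C(C)(C)C)O[C@@H]1/C=C(/C)CO | intermediate
16 | (2Z)-3-[(2R,3S,5R)-5-[(2S)-1-[tert-butyl(diphenyl)silyl]oxypropan-2-yl]-3-methoxyoxolan-2-yl]-2-methylprop-2-enal | CO[C@H]1C[C@H]([C@@H](C)CO[Si](c2ccccc2)(c2ccccc2)C(C)(C)C)O[C@@H]1/C=C(/C)C=O | intermediate
17 | but-2-yn-1-ol | CC#CCO | starting material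
18 | but-2-yn-1-yl methyl carbonate | CC#CCOC(=O)OC | intermediate
19 | 2-(buta-2,3-dien-2-yl)-4,4,5,5-tetramethyl-1,3,2-dioxaborolane | C=C=C(C)B1OC(C)(C)C(C)(C)O1 | intermediate
20 | (1Z,3R)-1-[(2R,3S,5R)-5-[(2S)-1-[tert-butyl(diphenyl)silyl]oxypropan-2-yl]-3-methoxyoxolan-2-yl]-2-methylhept-1-en-5-yn-3-ol | CO[C@H]1C[C@H]([C@@H](C)CO[Si](c2ccccc2)(c2ccccc2)C(C)(C)C)O[C@@H]1/C=C(/C)[C@H](O)CC#CC | intermediate
21 | tert-butyl-[(2S)-2-[(2R,4S,5R)-4-methoxy-5-[(1Z,3R)-3-[(4-methoxyphenyl)methoxy]-2-methylhept-1-en-5-yn-1-yl]oxolan-2-yl]propoxy]-diphenylsilane | CO[C@H]1C[C@H]([C@@H](C)CO[Si](c2ccccc2)(c2ccccc2)C(C)(C)C)O[C@@H]1/C=C(/C)[C@H](OCc3ccc(OC)cc3)CC#CC | intermediate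
22 | (2S)-2-[(2R,4S,5R)-4-methoxy-5-[(1Z,3R)-3-[(4-methoxyphenyl)methoxy]-2-methylhept-1-en-5-yn-1-yl]oxolan-2-yl]propan-1-ol | CO[C@H]1C[C@H]([C@@H](C)CO)O[C@@H]1/C=C(/C)[C@H](OCc3ccc(OC)cc3)CC#CC | intermediate
23 | (2R)-2-[(2R,4S,5R)-4-methoxy-5-[(1Z,3R)-3-[(4-methoxyphenyl)methoxy]-2-methylhept-1-en-5-yn-1-yl]oxolan-2-yl]propanal | CO[C@H]1C[C@H]([C@@H](C)C=O)O[C@@H]1/C=C(/C)[C@H](OCc3ccc(OC)cc3)CC#CC | intermediate
24 | (2E)-but-2-en-1-ol | C/C=C/CO | starting material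
25 | [(2R,3R)-3-methyloxiran-2-yl]methanol | OC[C@H]1O[C@@H]1C | intermediate
26 | (2S,3R)-3-methyloxirane-2-carbaldehyde (epoxy aldehyde, not isolated) | O=C[C@H]1O[C@@H]1C | intermediate
27 | (2R,3R)-2-[(E)-2-iodoethenyl]-3-methyloxirane | I/C=C/[C@H]1O[C@@H]1C | intermediate
28 | (1E,3R,4S)-4-[(2R,4S,5R)-4-methoxy-5-[(1Z,3R)-3-[(4-methoxyphenyl)methoxy]-2-methylhept-1-en-5-yn-1-yl]oxolan-2-yl]-1-[(2R,3R)-3-methyloxiran-2-yl]pent-1-en-3-ol | CO[C@H]1C[C@H]([C@@H](C)[C@H](O)/C=C/[C@H]2O[C@@H]2C)O[C@@H]1/C=C(/C)[C@H](OCc3ccc(OC)cc3)CC#CC | intermediate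
29 | 2-[bis(2,2,2-trifluoroethoxy)phosphoryl]propanoic acid (racemic) | CC(C(=O)O)P(=O)(OCC(F)(F)F)OCC(F)(F)F | intermediate
30 | (1E,3R,4R)-4-[(2R,4S,5R)-4-methoxy-5-[(1Z,3R)-3-[(4-methoxyphenyl)methoxy]-2-methylhept-1-en-5-yn-1-yl]oxolan-2-yl]-1-[(2R,3R)-3-methyloxiran-2-yl]pent-1-en-3-yl 2-[bis(2,2,2-trifluoroethoxy)phosphoryl]propanoate (both epimers at the phosphonate carbon) | CO[C@H]1C[C@H]([C@@H](C)[C@H](OC(=O)C(C)P(=O)(OCC(F)(F)F)OCC(F)(F)F)/C=C/[C@H]2O[C@@H]2C)O[C@@H]1/C=C(/C)[C@H](OCc3ccc(OC)cc3)CC#CC | intermediate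
31 | 2-(triphenyl-λ5-phosphanylidene)propanal | CC(C=O)=P(c1ccccc1)(c1ccccc1)c1ccccc1 | starting material
32 | but-2-ynal (not isolated) | CC#CC=O | intermediate
33 | (2E)-2-methylhex-2-en-4-ynal | CC#C/C=C(\C)C=O | intermediate
34 | (4R)-4-benzyl-3-[(2R,3R,4E)-3-hydroxy-2,4-dimethyloct-4-en-6-ynoyl]-1,3-oxazolidin-2-one | CC#C/C=C(\C)[C@H](O)[C@@H](C)C(=O)N1[C@H](Cc2ccccc2)COC1=O | intermediate
35 | (4R)-4-benzyl-3-[(2R,3R,4E)-2,4-dimethyl-3-(triethylsilyloxy)oct-4-en-6-ynoyl]-1,3-oxazolidin-2-one | CC#C/C=C(\C)[C@H](O[Si](CC)(CC)CC)[C@@H](C)C(=O)N1[C@H](Cc2ccccc2)COC1=O | intermediate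
36 | (2S,3R,4E)-2,4-dimethyl-3-(triethylsilyloxy)oct-4-en-6-yn-1-ol | CC#C/C=C(\C)[C@H](O[Si](CC)(CC)CC)[C@@H](C)CO | intermediate
37 | (2R,3R,4E)-2,4-dimethyl-3-(triethylsilyloxy)oct-4-en-6-ynal | CC#C/C=C(\C)[C@H](O[Si](CC)(CC)CC)[C@@H](C)C=O | intermediate
38 | (1E,3R,4R)-4-[(2R,4S,5R)-4-methoxy-5-[(1Z,3R)-3-[(4-methoxyphenyl)methoxy]-2-methylhept-1-en-5-yn-1-yl]oxolan-2-yl]-1-[(2R,3R)-3-methyloxiran-2-yl]pent-1-en-3-yl (2Z,4S,5R,6E)-2,4,6-trimethyl-5-(triethylsilyloxy)deca-2,6-dien-8-ynoate | CO[C@H]1C[C@H]([C@@H](C)[C@H](OC(=O)C(\C)=C/[C@H](C)[C@@H](O[Si](CC)(CC)CC)/C(C)=C/C#CC)/C=C/[C@H]2O[C@@H]2C)O[C@@H]1/C=C(/C)[C@H](OCc3ccc(OC)cc3)CC#CC | intermediate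
39 | C8≡C9 cycloalkyne macrolactone (2Z,4S,5R,6E,11R,12Z,14R,15S,17R,18R,19R; 5-OSiEt3; 11-O-(4-methoxybenzyl)) | CO[C@H]1C[C@H]2O[C@@H]1/C=C(/C)[C@H](OCc3ccc(OC)cc3)CC#C\C=C(/C)[C@H](O[Si](CC)(CC)CC)[C@@H](C)/C=C(/C)C(=O)O[C@H](/C=C/[C@H]1O[C@@H]1C)[C@@H]2C | intermediate
40 | (8Z)-diene macrolactone (5R-OSiEt3; 11-O-(4-methoxybenzyl); otherwise as target) | CO[C@H]1C[C@H]2O[C@@H]1/C=C(/C)[C@H](OCc3ccc(OC)cc3)C/C=C\C=C(/C)[C@H](O[Si](CC)(CC)CC)[C@@H](C)/C=C(/C)C(=O)O[C@H](/C=C/[C@H]1O[C@@H]1C)[C@@H]2C | intermediate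
41 | C5 alcohol macrolactone (5R-OH; 11-O-(4-methoxybenzyl)) | CO[C@H]1C[C@H]2O[C@@H]1/C=C(/C)[C@H](OCc3ccc(OC)cc3)C/C=C\C=C(/C)[C@H](O)[C@@H](C)/C=C(/C)C(=O)O[C@H](/C=C/[C@H]1O[C@@H]1C)[C@@H]2C | intermediate
42 | C5 ketone macrolactone (11-O-(4-methoxybenzyl) ether of the target) | CO[C@H]1C[C@H]2O[C@@H]1/C=C(/C)[C@H](OCc3ccc(OC)cc3)C/C=C\C=C(/C)C(=O)[C@@H](C)/C=C(/C)C(=O)O[C@H](/C=C/[C@H]1O[C@@H]1C)[C@@H]2C | intermediate
43 | CNP0117824.1 (2Z,4S,6E,8Z,11R,12Z,14R,15S,17R,18R,19R,20E,22R,23R) | CO[C@H]1C[C@H]2O[C@@H]1/C=C(/C)[C@H](O)C/C=C\C=C(/C)C(=O)[C@@H](C)/C=C(/C)C(=O)O[C@H](/C=C/[C@H]1O[C@@H]1C)[C@@H]2C | target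

**Step count and risks**

Total: 35 steps. Longest linear sequence: 25 steps (1–13, 16–19, 22, 24, 30–35).

Step 16, the proposed new reaction, is the most uncertain: the 1-methyl group on the boron-bearing carbon and the hindered Z-enal may slow the catalysed addition or lower the selectivity. The fallback uses known chemistry and sets out from enal 16. The established (R)-TRIP-catalysed propargylation with unsubstituted allenylboronic acid pinacol ester (toluene, 4 Å sieves, −20 °C) gives the terminal-alkyne alcohol (1Z,3R)-1-[(2R,3S,5R)-5-[(2S)-1-[tert-butyl(diphenyl)silyl]oxypropan-2-yl]-3-methoxyoxolan-2-yl]-2-methylhex-1-en-5-yn-3-ol F1. NaH, 4-methoxybenzyl chloride and Bu4NI give its 4-methoxybenzyl ether F2. Deprotonation of the terminal alkyne with n-BuLi (THF, −78 °C) and quenching with MeI caps the alkyne and delivers 21, where the route is rejoined; step 17 is then not needed.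

Step 22 may give a poor 19R:19S ratio, since the substrate control in Nozaki–Hiyama–Kishi additions to α-methyl aldehydes is often modest. The fallback sets out from the C19-epimer mixture of 28 formed from 23 and 27. Buffered Dess–Martin oxidation gives the enone (1E,4R)-4-[(2R,4S,5R)-4-methoxy-5-[(1Z,3R)-3-[(4-methoxyphenyl)methoxy]-2-methylhept-1-en-5-yn-1-yl]oxolan-2-yl]-1-[(2R,3R)-3-methyloxiran-2-yl]pent-1-en-3-one F3. Reagent-controlled reduction with (R)-2-methyl-CBS-oxazaborolidine and catecholborane (toluene, −78 °C; alkenyl as the large group) returns the single 19R alcohol 28.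

Step 30 joins two advanced pieces with a base; Z:E erosion or epimerisation of the α-methyl aldehyde would be costly. The fallback reverses the order of the two bond formations and sets out from aldehyde 37. Still–Gennari olefination with the simple phosphonate 13 (KN(SiMe3)2, 18-crown-6, THF, −78 °C) gives ethyl (2Z,4S,5R,6E)-2,4,6-trimethyl-5-(triethylsilyloxy)deca-2,6-dien-8-ynoate F4. Hydrolysis with LiOH (THF–MeOH–H2O, 23 °C) gives (2Z,4S,5R,6E)-2,4,6-trimethyl-5-(triethylsilyloxy)deca-2,6-dien-8-ynoic acid F5. Yamaguchi esterification of alcohol 28 with F5 (2,4,6-trichlorobenzoyl chloride, Et3N, THF; then 28, DMAP, toluene, 0 → 23 °C) gives 38, where the route is rejoined; steps 23 and 24 are then not needed.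

**Further compounds**
F1 | step 16 | (1Z,3R)-1-[(2R,3S,5R)-5-[(2S)-1-[tert-butyl(diphenyl)silyl]oxypropan-2-yl]-3-methoxyoxolan-2-yl]-2-methylhex-1-en-5-yn-3-ol | CO[C@H]1C[C@H]([C@@H](C)CO[Si](c2ccccc2)(c2ccccc2)C(C)(C)C)O[C@@H]1/C=C(/C)[C@H](O)CC#C
F2 | step 16 | 4-methoxybenzyl ether of F1 | CO[C@H]1C[C@H]([C@@H](C)CO[Si](c2ccccc2)(c2ccccc2)C(C)(C)C)O[C@@H]1/C=C(/C)[C@H](OCc3ccc(OC)cc3)CC#C
F3 | step 22 | (1E,4R)-4-[(2R,4S,5R)-4-methoxy-5-[(1Z,3R)-3-[(4-methoxyphenyl)methoxy]-2-methylhept-1-en-5-yn-1-yl]oxolan-2-yl]-1-[(2R,3R)-3-methyloxiran-2-yl]pent-1-en-3-one | CO[C@H]1C[C@H]([C@@H](C)C(=O)/C=C/[C@H]2O[C@@H]2C)O[C@@H]1/C=C(/C)[C@H](OCc3ccc(OC)cc3)CC#CC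
F4 | step 30 | ethyl (2Z,4S,5R,6E)-2,4,6-trimethyl-5-(triethylsilyloxy)deca-2,6-dien-8-ynoate | CCOC(=O)C(\C)=C/[C@H](C)[C@@H](O[Si](CC)(CC)CC)/C(C)=C/C#CC
F5 | step 30 | (2Z,4S,5R,6E)-2,4,6-trimethyl-5-(triethylsilyloxy)deca-2,6-dien-8-ynoic acid | OC(=O)C(\C)=C/[C@H](C)[C@@H](O[Si](CC)(CC)CC)/C(C)=C/C#CC
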